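I set the charge of starting material by asking how much target the catalyst can turn out in the run, so I count the lifetimes of one trip round the cycle.

in all of them: gas 7.0 mM (held); free catalyst 0.14 mM; time 8.0 min
- midnight: starting material 0.0040 M
- autumn: starting material 0.0080 M
- winter: starting material 0.015 M
- dawn: starting material 0.030 M
- dusk: starting material 0.060 M

    reagent + free catalyst ⇌ catalyst intermediate A (K1 = 78 L mol⁻¹, k1 = 64.6 L mol⁻¹ s⁻¹)
    catalyst intermediate A → catalyst intermediate B (k2 = 28.9 s⁻¹)
    starting material + catalyst intermediate B ⇌ catalyst intermediate C (K3 = 350 L mol⁻¹, k3 = 414 L mol⁻¹ s⁻¹)
    catalyst intermediate C ⇌ catalyst intermediate D (K4 = 0.34, k4 = 238 s⁻¹)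
    catalyst intermediate D ⇌ released group + catalyst intermediate E (K5 = 0.71 M, k5 = 55.7 s⁻¹)
    catalyst intermediate E ⇌ free catalyst + target (K6 = 0.177 M, k6 = 2.38 s⁻¹)
    gas ⇌ reagent, rate k7*(csat - [reagent]) (k7 = 0.0271 s⁻¹, csat = 7.0 mM)
    reagent → decomposition product (k8 = 2.54 × 10⁻⁶ s⁻¹)

1. [target] at the end for midnight, autumn, winter, dawn, dusk, in this order
2. how that number moves from the first to the last of them (hardly changes / falls all the way / falls, then rises / rises, then falls / rises all the way)

- at the start none of reagent is dissolved
- "hardly changes" means that all values lie within two and a half points (for a concentration: within two and a half percent of the largest)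
- run time (midnight): 8.0 min

- Free catalyst waits 2.21 s for reagent even at full dissolved strength, and catalyst intermediate E lasts 0.420 s before it gives up target. Catalyst intermediate A lasts 0.0346 s, far shorter, so I keep the two long waits, 2.63 s a trip.
- That pace draws reagent at 3.19 mM min⁻¹, and the gas can supply this only if dissolved reagent sits 28.0 % below saturation. One pass with that lower level stretches the trip to 3.49 s, longer than before.
- Reagent starts at nothing and takes about 36.9 s to fill, much shorter than the run, so I subtract that lag once. This gives 0.0178 M of target, the run capacity: what one catalyst charge can make in the run while starting material lasts.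
- First setting, the charge of starting material. I read the capacity as a fraction of each charge: 444 % for midnight, 222 % for autumn, 118 % for winter, 59.2 % for dawn and 29.6 % for dusk. I commit to full conversion in the first three flasks and to those fractions in the last two.
- The charge also enters the trip through catalyst intermediate B, which lasts 0.0805 s at the dawn charge and 0.0403 s at the dusk charge. Both are far shorter than a trip, so I expect dusk to make barely more target than dawn.
- Second setting, the run length. Capacity grows with the time past the lag, so at 80.0 min I reckon 318 % of the dusk charge and expect dusk to finish.
- The forecast gives 0.004 M, 0.008 M, 0.0145 M, 0.0168 M and 0.0171 M, and its shape is rises all the way, on the ground that “The two lowest loadings therefore convert essentially completely”. It parts from me at winter, where it stops at 96.7 % of the charge, and at the top, where it stands below my capacity.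
- The flask gives 0.00400 M, 0.00800 M, 0.0148 M, 0.0172 M and 0.0175 M, and the number rises all the way.

In dawn the capacity is 59.2 % of the charge against 57.3 % target at 8.00 min, and in winter it is 118 % against 98.7 %, with 1.26 % of the starting material left. In dusk it is 29.6 % against 29.2 %, while free catalyst, the resting state, holds 75.0 % of the catalyst charged, more than any other form of the catalyst, and at ten times the run, 80.0 min, target stands at 100 %.

(The numbers of this flask were set for the occasion; what happens was integrated by code.)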